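**Plan**

1. Retrosynthesis (core numbered as a chroman-4-one, O1 to C8a): the acid is unmasked last; the C8–prenyl bond is cut next, leaving a 5,7-dihydroxychroman-4-one; the carbocycle is then cut at C7–C8 and C5–C6 into the 2,3-dihydropyran-4-one 5-carboxylate 16 and the 3-pentylglutaric half ester 23; 16 is cut into an acetoacetate, an anti-3-hydroxy-2-methylbutanoic acid and a cyclobutylmethyl iodide.
2. Enabling feature: the carbocycle is a masked phloroglucinol. C5 and C7 are carbonyl-level carbons with C6 between them, and C8 is the γ-carbon of the vinylogous ester O1–C8a=C4a–C4=O. A pyranone that carries C5 as its ester and C8 as an acidic CH2 is therefore nucleophilic at C8 and electrophilic at C5, the exact complement of an alkanoyl chloride (electrophilic C7, enolisable C6).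
3. Forward order: the pyranone (ring B) arises first by C-acylation and cyclodehydration; the carbocycle (ring A) second by one-pot γ-acylation, Claisen closure and aromatisation; the quaternary C8 third by prenylation; the ester is hydrolysed last.
4. Stereochemistry: the cyclobutane centres come from (1S,5S)-verbenone (pinane C1, C5, C6 and C7 become the four-membered ring, C4 with its methyl the isopropenyl group, C2 the CH2 link). C2 comes from methyl (R)-3-hydroxybutanoate and C3 from anti (Fráter–Seebach) methylation, trans also being the thermodynamic arrangement. The side-chain centre comes from desymmetrisation of 3-pentylglutaric anhydride, and C8 from ligand-controlled palladium prenylation.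

Key step: step 15

Assumption: in the two catalyst-controlled steps (14 and 16) the sense of induction is the one expected from the usual working models; in each case the pseudo-enantiomeric or mirror-image catalyst [(DHQD)2AQN; the (1S,2S)-ligand] is equally available and would be used if the opposite sense were found.

**Route**

Step 1
Reactants: 1 (1S,5S)-(−)-verbenone
Product: 3 (1S,3R)-3-acetyl-2,2-dimethylcyclobutane-1-carboxylic acid, via keto acid 2 (not isolated)
Conditions: RuCl3·3H2O (cat.), NaIO4 (4.2 equiv), CCl4/MeCN/H2O, rt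
Reagents that add atoms: sodium periodate [Na+].[O-]I(=O)(=O)=O; water O
Why: Oxidative cleavage of the enone C=C by RuO4 (made in situ, catalytic) gives the methyl ketone and the α-keto acid 2, which is cleaved once more with loss of CO2, while the cis-1,3-disubstituted cyclobutane and both of its stereocentres are taken over unchanged from the pinane skeleton.

Step 2
Reactants: 3 (1S,3R)-3-acetyl-2,2-dimethylcyclobutane-1-carboxylic acid
Product: 4 (1S,3S)-2,2-dimethyl-3-(prop-1-en-2-yl)cyclobutane-1-carboxylic acid
Conditions: Ph3PCH3Br (2.6 equiv), KOtBu (3.6 equiv), THF, 0 °C to rt; aq. citric acid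
Reagents that add atoms: methyltriphenylphosphonium bromide C[P+](c1ccccc1)(c1ccccc1)c1ccccc1.[Br-]
Why: Wittig methylenation of the methyl ketone, with the acid masked in the flask as its inert potassium carboxylate, should give the isopropenyl group, and a short reaction at low temperature limits enolisation so that the cis ring configuration is kept.

Step 3
Reactants: 4 (1S,3S)-2,2-dimethyl-3-(prop-1-en-2-yl)cyclobutane-1-carboxylic acid
Product: 5 [(1S,3S)-2,2-dimethyl-3-(prop-1-en-2-yl)cyclobutyl]methanol
Conditions: LiAlH4, THF, 0 °C to reflux; H2O work-up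
Reagents that add atoms: none
Why: Hydride reduction of the carboxylic acid to the primary alcohol leaves the isolated 1,1-disubstituted alkene and both ring stereocentres untouched.

Step 4
Reactants: 5 [(1S,3S)-2,2-dimethyl-3-(prop-1-en-2-yl)cyclobutyl]methanol
Product: 6 (1S,3S)-1-(iodomethyl)-2,2-dimethyl-3-(prop-1-en-2-yl)cyclobutane
Conditions: I2, PPh3, imidazole, CH2Cl2, 0 °C to rt, dark
Reagents that add atoms: iodine II
Why: The Appel reaction replaces the hydroxyl by SN2 attack of iodide on the alkoxyphosphonium ion at the primary carbon, so no cyclobutylcarbinyl cation (and no ring expansion) can arise.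

Step 5
Reactants: 7 methyl acetoacetate; 6 (1S,3S)-1-(iodomethyl)-2,2-dimethyl-3-(prop-1-en-2-yl)cyclobutane
Product: 8 methyl 5-[(1S,3S)-2,2-dimethyl-3-(prop-1-en-2-yl)cyclobutyl]-3-oxopentanoate
Conditions: NaH (1.1 equiv), THF, 0 °C; n-BuLi (1.05 equiv), 0 °C; 6, DMPU, 0 °C to rt; aqueous work-up
Reagents that add atoms: none
Why: Acetoacetate dianion alkylation: the γ-carbanion is the more reactive site of the dianion and displaces the primary iodide by SN2, leaving the central carbon free for the later acylation.

Step 6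
Reactants: 9 methyl (R)-3-hydroxybutanoate
Product: 10 methyl (2R,3R)-3-hydroxy-2-methylbutanoate
Conditions: LiN(iPr)2 (2.2 equiv), THF, −50 to −20 °C; MeI, DMPU, −78 to 0 °C
Reagents that add atoms: iodomethane CI
Why: Fráter–Seebach alkylation: the chelated lithium alkoxide enolate is methylated on the face away from the C3 methyl group, which sets the (2R) centre anti to the (3R) centre taken from 9.

Step 7
Reactants: 10 methyl (2R,3R)-3-hydroxy-2-methylbutanoate
Product: 11 methyl (2R,3R)-3-[(tert-butyldimethylsilyl)oxy]-2-methylbutanoate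
Conditions: TBSCl, imidazole, DMF, rt
Reagents that add atoms: tert-butyldimethylsilyl chloride CC(C)(C)[Si](C)(C)Cl
Why: Standard imidazole-mediated silylation protects the secondary alcohol so that the acid can later be activated as its chloride.

Step 8
Reactants: 11 methyl (2R,3R)-3-[(tert-butyldimethylsilyl)oxy]-2-methylbutanoate
Product: 12 (2R,3R)-3-[(tert-butyldimethylsilyl)oxy]-2-methylbutanoic acid
Conditions: LiOH, THF/MeOH/H2O, 0 °C to rt; 1 M HCl to pH 4, 0 °C
Reagents that add atoms: lithium hydroxide [Li+].[OH-]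
Why: Saponification of the methyl ester; the β-silyloxy group is a poor leaving group, so elimination should be minor, and the α-centre is in any case the one that is thermodynamically trans in the pyranone.

Step 9
Reactants: 12 (2R,3R)-3-[(tert-butyldimethylsilyl)oxy]-2-methylbutanoic acid; 8 methyl 5-[(1S,3S)-2,2-dimethyl-3-(prop-1-en-2-yl)cyclobutyl]-3-oxopentanoate
Product: 14 methyl 2-{(2R,3R)-3-[(tert-butyldimethylsilyl)oxy]-2-methylbutanoyl}-5-[(1S,3S)-2,2-dimethyl-3-(prop-1-en-2-yl)cyclobutyl]-3-oxopentanoate, via acid chloride 13 (not isolated)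
Conditions: 12, 1-chloro-N,N,2-trimethylprop-1-en-1-amine, CH2Cl2, 0 °C to rt; then added to 8, MgCl2, pyridine, CH2Cl2, 0 °C to rt
Reagents that add atoms: none
Why: Magnesium chloride–amine soft enolisation gives the chelated magnesium enolate of the β-keto ester, which is C-acylated at its central carbon by acid chloride 13 (made under neutral conditions, so the silyl ether survives).

Step 10
Reactants: 14 methyl 2-{(2R,3R)-3-[(tert-butyldimethylsilyl)oxy]-2-methylbutanoyl}-5-[(1S,3S)-2,2-dimethyl-3-(prop-1-en-2-yl)cyclobutyl]-3-oxopentanoate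
Product: 16 methyl (2R,3R)-6-{2-[(1S,3S)-2,2-dimethyl-3-(prop-1-en-2-yl)cyclobutyl]ethyl}-2,3-dimethyl-4-oxo-3,4-dihydro-2H-pyran-5-carboxylate, via hydroxy tricarbonyl 15 (not isolated)
Conditions: 48% aq. HF, MeCN, 0 °C to rt
Reagents that add atoms: none
Why: Desilylation frees the δ-hydroxyl, which adds to the side-chain ketone (six-membered hemiketal) and loses water to the doubly conjugated dihydropyranone (cyclodehydration); ketone attack should outrun lactonisation onto the methyl ester under mild acid, and the 3-methyl group settles trans (diequatorial) to the 2-methyl group.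

Step 11
Reactants: 17 methyl (E)-oct-2-enoate; 18 dimethyl malonate
Product: 19 trimethyl 2-pentylpropane-1,1,3-tricarboxylate
Conditions: NaOMe (0.2 equiv), MeOH, reflux
Reagents that add atoms: none
Why: Michael addition of the malonate anion to the β-alkyl acrylate builds the symmetric 3-pentylglutarate skeleton.

Step 12
Reactants: 19 trimethyl 2-pentylpropane-1,1,3-tricarboxylate
Product: 21 3-pentylpentanedioic acid, via triacid 20 (not isolated)
Conditions: 6 M HCl, AcOH, reflux
Reagents that add atoms: water O
Why: Acid hydrolysis of the three esters followed by thermal decarboxylation of the malonic acid unit of 20.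

Step 13
Reactants: 21 3-pentylpentanedioic acid
Product: 22 3-pentylglutaric anhydride (4-pentyloxane-2,6-dione)
Conditions: Ac2O, reflux; distillation
Reagents that add atoms: none
Why: Cyclodehydration of a glutaric acid to its six-membered anhydride by acetic anhydride.

Step 14
Reactants: 22 3-pentylglutaric anhydride
Product: 23 (3R)-3-(2-methoxy-2-oxoethyl)octanoic acid
Conditions: (DHQ)2AQN (10 mol%), MeOH (10 equiv), Et2O, −40 °C
Reagents that add atoms: methanol CO
Why: Cinchona-alkaloid-catalysed desymmetrising alcoholysis of a prochiral 3-substituted glutaric anhydride: general-base delivery of methanol inside the chiral pocket selects one of the two enantiotopic carbonyl groups and so sets the side-chain stereocentre.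

Step 15
Reactants: 23 (3R)-3-(2-methoxy-2-oxoethyl)octanoic acid; 16 methyl (2R,3R)-6-{2-[(1S,3S)-2,2-dimethyl-3-(prop-1-en-2-yl)cyclobutyl]ethyl}-2,3-dimethyl-4-oxo-3,4-dihydro-2H-pyran-5-carboxylate
Product: 26 methyl (3S)-3-[(2R,3R)-8-{[(1R,3S)-2,2-dimethyl-3-(prop-1-en-2-yl)cyclobutyl]methyl}-5,7-dihydroxy-2,3-dimethyl-4-oxo-3,4-dihydro-2H-chromen-6-yl]octanoate, via acid chloride 24 (not isolated), via triketo diester 25 (not isolated)
Conditions: 23, 1-chloro-N,N,2-trimethylprop-1-en-1-amine, CH2Cl2, 0 °C to rt, solvent changed to THF; 16, LiN(SiMe3)2 (3.3 equiv), THF, −78 °C; then 24, −78 °C to rt; aqueous work-up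
Reagents that add atoms: none
Why: LiN(SiMe3)2 removes a proton from the CH2 group on C6 of the pyranone, the γ-position that is vinylogous to both the C4 ketone and the C5 ester, and the lithium dienolate is C-acylated there by acid chloride 24 to give triketo diester 25 (first new bond, the later C7–C8 bond). Excess base then enolises the new ketone towards its only other α-carbon, and this enolate attacks the ring ester in a Claisen (Dieckmann-type) condensation with loss of methoxide (second new bond, the later C5–C6 bond); tautomerisation of the cyclohexanetrione to the 5,7-dihydroxy aromatic ring makes the sequence irreversible. The closest known reaction types are the γ-acylation of dioxinone and toluate dienolates with acid chlorides and the biomimetic Claisen cyclisation of 3,5,7-triketo esters to acylphloroglucinols, a carbonyl variant of the Staunton–Weinreb annulation. The one ring that is closed is the carbocycle, by a 6-(enolexo)-exo-trig attack of the enolate carbon on the ester carbonyl. No stereocentre is created: the side-chain centre of 24 is β to both carbonyl groups and cannot enolise, the cyclobutane centres are remote, and C3 of the pyranone, should it epimerise, returns to the trans arrangement with C2. The step needs γ- over α′-deprotonation (secured by the double vinylogous activation of the γ-CH2), C- over O-acylation (lithium counter-ion in THF at low temperature, as with dioxinone dienolates) and Claisen over aldol closure (attack on the C4 ketone would give a bridged ring that cannot aromatise).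

Step 16
Reactants: 26 methyl (3S)-3-[(2R,3R)-8-{[(1R,3S)-2,2-dimethyl-3-(prop-1-en-2-yl)cyclobutyl]methyl}-5,7-dihydroxy-2,3-dimethyl-4-oxo-3,4-dihydro-2H-chromen-6-yl]octanoate
Product: 27 methyl (3S)-3-[(2R,3R,8R)-8-{[(1R,3S)-2,2-dimethyl-3-(prop-1-en-2-yl)cyclobutyl]methyl}-5-hydroxy-2,3-dimethyl-8-(3-methylbut-2-en-1-yl)-4,7-dioxo-3,4,7,8-tetrahydro-2H-chromen-6-yl]octanoate
Conditions: Pd2(dba)3·CHCl3 (2.5 mol%), (1R,2R)-N,N′-bis[2-(diphenylphosphanyl)benzoyl]cyclohexane-1,2-diamine (7.5 mol%), prenyl acetate (1.2 equiv), Cs2CO3 (1.1 equiv), CH2Cl2, 0 °C to rt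
Reagents that add atoms: prenyl acetate (3-methylbut-2-en-1-yl acetate) CC(C)=CCOC(C)=O
Why: Proposed new method: zerovalent palladium ionises prenyl acetate to a cationic (1,1-dimethylallyl)palladium complex held in the chiral pocket of the diphosphine; the caesium 7-phenolate of 26 (the 5-OH is tied up in a hydrogen bond to the C4 ketone) attacks the unsubstituted allyl terminus from outside the metal through C8, the ring carbon flanked by O1 and the phenolate oxygen, O-prenylation being reversible under the catalyst while C-prenylation is not; C8 should be preferred over C6 because C6 carries an α-branched chain, and the ligand, not the remote stereocentres, selects the face of the planar phenolate and thereby the (8R) configuration; the closest known reaction types are the palladium-catalysed enantioselective prenylation of oxindoles, the palladium-catalysed allylic dearomatisation of naphthols (Tsuji–Trost reaction) and the base-mediated alkylative dearomatisation of acylphloroglucinols.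

Step 17
Reactants: 27 methyl (3S)-3-[(2R,3R,8R)-8-{[(1R,3S)-2,2-dimethyl-3-(prop-1-en-2-yl)cyclobutyl]methyl}-5-hydroxy-2,3-dimethyl-8-(3-methylbut-2-en-1-yl)-4,7-dioxo-3,4,7,8-tetrahydro-2H-chromen-6-yl]octanoate
Product: 28 (3S)-3-[(2R,3R,8R)-8-{[(1R,3S)-2,2-dimethyl-3-(prop-1-en-2-yl)cyclobutyl]methyl}-5-hydroxy-2,3-dimethyl-8-(3-methylbut-2-en-1-yl)-4,7-dioxo-3,4,7,8-tetrahydro-2H-chromen-6-yl]octanoic acid
Conditions: LiOH (5 equiv), THF/MeOH/H2O, 0 °C to rt; 0.5 M HCl to pH 4, 0 °C
Reagents that add atoms: lithium hydroxide [Li+].[OH-]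
Why: Saponification of the unhindered primary methyl ester; under LiOH the enolised triketone is present as its enolate and so should resist retro-Claisen cleavage and pyranone ring opening, and cold acidification only to pH 4 spares the isopropenylcyclobutane and the prenyl group.

**Compound list**

1 | (1S,5S)-(−)-verbenone [(1S,5S)-4,6,6-trimethylbicyclo[3.1.1]hept-3-en-2-one] | CC1=CC(=O)[C@H]2C[C@@H]1C2(C)C | starting material
2 | 2-[(1S,3R)-3-acetyl-2,2-dimethylcyclobutyl]-2-oxoacetic acid | OC(=O)C(=O)[C@H]1C[C@@H](C(C)=O)C1(C)C | intermediate (not isolated)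
3 | (1S,3R)-3-acetyl-2,2-dimethylcyclobutane-1-carboxylic acid [(−)-cis-pinononic acid] | OC(=O)[C@H]1C[C@@H](C(C)=O)C1(C)C | intermediate
4 | (1S,3S)-2,2-dimethyl-3-(prop-1-en-2-yl)cyclobutane-1-carboxylic acid | OC(=O)[C@H]1C[C@@H](C(C)=C)C1(C)C | intermediate
5 | [(1S,3S)-2,2-dimethyl-3-(prop-1-en-2-yl)cyclobutyl]methanol | OC[C@H]1C[C@@H](C(C)=C)C1(C)C | intermediate
6 | (1S,3S)-1-(iodomethyl)-2,2-dimethyl-3-(prop-1-en-2-yl)cyclobutane | IC[C@H]1C[C@@H](C(C)=C)C1(C)C | intermediate
7 | methyl acetoacetate | CC(=O)CC(=O)OC | starting material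
8 | methyl 5-[(1S,3S)-2,2-dimethyl-3-(prop-1-en-2-yl)cyclobutyl]-3-oxopentanoate | COC(=O)CC(=O)CC[C@H]1C[C@@H](C(C)=C)C1(C)C | intermediate
9 | methyl (R)-3-hydroxybutanoate | C[C@@H](O)CC(=O)OC | starting material
10 | methyl (2R,3R)-3-hydroxy-2-methylbutanoate | C[C@@H](O)[C@@H](C)C(=O)OC | intermediate
11 | methyl (2R,3R)-3-[(tert-butyldimethylsilyl)oxy]-2-methylbutanoate | C[C@@H](O[Si](C)(C)C(C)(C)C)[C@@H](C)C(=O)OC | intermediate
12 | (2R,3R)-3-[(tert-butyldimethylsilyl)oxy]-2-methylbutanoic acid | C[C@@H](O[Si](C)(C)C(C)(C)C)[C@@H](C)C(=O)O | intermediate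
13 | (2R,3R)-3-[(tert-butyldimethylsilyl)oxy]-2-methylbutanoyl chloride | C[C@@H](O[Si](C)(C)C(C)(C)C)[C@@H](C)C(=O)Cl | intermediate (not isolated)
14 | methyl 2-{(2R,3R)-3-[(tert-butyldimethylsilyl)oxy]-2-methylbutanoyl}-5-[(1S,3S)-2,2-dimethyl-3-(prop-1-en-2-yl)cyclobutyl]-3-oxopentanoate (enolised tricarbonyl; the central carbon is labile and left unassigned) | COC(=O)C(C(=O)[C@H](C)[C@@H](C)O[Si](C)(C)C(C)(C)C)C(=O)CC[C@H]1C[C@@H](C(C)=C)C1(C)C | intermediate
15 | methyl 5-[(1S,3S)-2,2-dimethyl-3-(prop-1-en-2-yl)cyclobutyl]-2-[(2R,3R)-3-hydroxy-2-methylbutanoyl]-3-oxopentanoate (central carbon unassigned) | COC(=O)C(C(=O)[C@H](C)[C@@H](C)O)C(=O)CC[C@H]1C[C@@H](C(C)=C)C1(C)C | intermediate (not isolated)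
16 | methyl (2R,3R)-6-{2-[(1S,3S)-2,2-dimethyl-3-(prop-1-en-2-yl)cyclobutyl]ethyl}-2,3-dimethyl-4-oxo-3,4-dihydro-2H-pyran-5-carboxylate | COC(=O)C1=C(CC[C@H]2C[C@@H](C(C)=C)C2(C)C)O[C@H](C)[C@@H](C)C1=O | intermediate
17 | methyl (E)-oct-2-enoate | CCCCC/C=C/C(=O)OC | starting material
18 | dimethyl malonate | COC(=O)CC(=O)OC | starting material
19 | trimethyl 2-pentylpropane-1,1,3-tricarboxylate | COC(=O)CC(CCCCC)C(C(=O)OC)C(=O)OC | intermediate
20 | 2-pentylpropane-1,1,3-tricarboxylic acid | OC(=O)CC(CCCCC)C(C(=O)O)C(=O)O | intermediate (not isolated)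
21 | 3-pentylpentanedioic acid (3-pentylglutaric acid) | OC(=O)CC(CCCCC)CC(=O)O | intermediate
22 | 3-pentylglutaric anhydride (4-pentyloxane-2,6-dione) | CCCCCC1CC(=O)OC(=O)C1 | intermediate
23 | (3R)-3-(2-methoxy-2-oxoethyl)octanoic acid | OC(=O)C[C@@H](CCCCC)CC(=O)OC | intermediate
24 | methyl (3S)-3-(2-chloro-2-oxoethyl)octanoate | ClC(=O)C[C@@H](CCCCC)CC(=O)OC | intermediate (not isolated)
25 | methyl (2R,3R)-6-{(5R)-1-[(1R,3S)-2,2-dimethyl-3-(prop-1-en-2-yl)cyclobutyl]-5-(2-methoxy-2-oxoethyl)-3-oxodecan-2-yl}-2,3-dimethyl-4-oxo-3,4-dihydro-2H-pyran-5-carboxylate (C2 of the decanyl chain is labile and left unassigned) | COC(=O)C[C@H](CCCCC)CC(=O)C(C[C@H]1C[C@@H](C(C)=C)C1(C)C)C1=C(C(=O)OC)C(=O)[C@H](C)[C@@H](C)O1 | intermediate (not isolated)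
26 | methyl (3S)-3-[(2R,3R)-8-{[(1R,3S)-2,2-dimethyl-3-(prop-1-en-2-yl)cyclobutyl]methyl}-5,7-dihydroxy-2,3-dimethyl-4-oxo-3,4-dihydro-2H-chromen-6-yl]octanoate | COC(=O)C[C@H](CCCCC)c1c(O)c(C[C@H]3C[C@@H](C(C)=C)C3(C)C)c2O[C@H](C)[C@@H](C)C(=O)c2c1O | intermediate
27 | methyl (3S)-3-[(2R,3R,8R)-8-{[(1R,3S)-2,2-dimethyl-3-(prop-1-en-2-yl)cyclobutyl]methyl}-5-hydroxy-2,3-dimethyl-8-(3-methylbut-2-en-1-yl)-4,7-dioxo-3,4,7,8-tetrahydro-2H-chromen-6-yl]octanoate | C=C(C)[C@@H]1C[C@H](C[C@@]2(CC=C(C)C)C(=O)C([C@@H](CCCCC)CC(=O)OC)=C(O)C3=C2O[C@H](C)[C@@H](C)C3=O)C1(C)C | intermediate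
28 | (3S)-3-[(2R,3R,8R)-8-{[(1R,3S)-2,2-dimethyl-3-(prop-1-en-2-yl)cyclobutyl]methyl}-5-hydroxy-2,3-dimethyl-8-(3-methylbut-2-en-1-yl)-4,7-dioxo-3,4,7,8-tetrahydro-2H-chromen-6-yl]octanoic acid | C=C(C)[C@@H]1C[C@H](C[C@@]2(CC=C(C)C)C(=O)C([C@@H](CCCCC)CC(=O)O)=C(O)C3=C2O[C@H](C)[C@@H](C)C3=O)C1(C)C | target

**Step count**

Total: 17 steps. Longest linear sequence: 10 steps (1, 2, 3, 4, 5, 9, 10, 15, 16, 17).

**Steps most likely to fail**

Step 16 (Proposed new method). The catalyst may discriminate the two faces of the planar phenolate only weakly, or be mismatched with the substrate. Attack through C6 or through oxygen may compete with attack through C8, and the acidic product may be prenylated a second time. Fallback (known chemistry, no catalyst control), setting out from 26 and coming back at 27: 26 is converted with LiN(SiMe3)2 (2.1 equiv) in THF at 0 °C into its dianion and treated with prenyl bromide. This is the classical alkylative dearomatisation of an acylphloroglucinol, which C-alkylates the ring carbon lying between two oxygens. It should give 27 together with its C8 epimer, methyl (3S)-3-[(2R,3R,8S)-8-{[(1R,3S)-2,2-dimethyl-3-(prop-1-en-2-yl)cyclobutyl]methyl}-5-hydroxy-2,3-dimethyl-8-(3-methylbut-2-en-1-yl)-4,7-dioxo-3,4,7,8-tetrahydro-2H-chromen-6-yl]octanoate F1. The two diastereomers are separated by preparative HPLC and 27 goes on to step 17.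

Step 15. The dienolate may be acylated on oxygen instead of on the γ-carbon, proton transfer from the acidic acylation product may quench unreacted dienolate, and the ring closure may stall at the open triketone. Fallback, setting out from 16 and coming back at 26, with the two bonds made in separate, neutral and then alkoxide-mediated operations: 16 is deprotonated with LiN(SiMe3)2 and trapped with TBSCl at −78 °C to give the silyl dienol ether methyl (2R,3R)-4-[(tert-butyldimethylsilyl)oxy]-6-{2-[(1R,3S)-2,2-dimethyl-3-(prop-1-en-2-yl)cyclobutyl]ethylidene}-2,3-dimethyl-3,6-dihydro-2H-pyran-5-carboxylate F2. F2 is C-acylated at its terminal carbon by acid chloride 24 (made from 23 as in step 15) in CH2Cl2 with catalytic Me3SiOTf (vinylogous Mukaiyama-type acylation, as known for silyloxydienes and acid chlorides). The triketo diester 25 is isolated and closed with NaOMe in MeOH at rt (Claisen cyclisation and aromatisation) to 26.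

Step 5. The SN2 displacement at the β-branched primary carbon of 6 may be slow, so that proton transfer, elimination to the methylenecyclobutane or O-alkylation take over. Fallback, setting out from 5 and coming back at 8, which replaces the displacement by a carbonyl olefination: Dess–Martin oxidation of 5 gives (1S,3S)-2,2-dimethyl-3-(prop-1-en-2-yl)cyclobutane-1-carbaldehyde F3. Wittig olefination of F3 with the stabilised ylide methyl 3-oxo-4-(triphenyl-λ5-phosphanylidene)butanoate in THF gives methyl (4E)-5-[(1R,3S)-2,2-dimethyl-3-(prop-1-en-2-yl)cyclobutyl]-3-oxopent-4-enoate F4. Conjugate reduction of the enone with the copper hydride [(Ph3P)CuH]6, which should leave the isolated isopropenyl group alone, gives 8.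

Further compounds
F1 | step 16 | methyl (3S)-3-[(2R,3R,8S)-8-{[(1R,3S)-2,2-dimethyl-3-(prop-1-en-2-yl)cyclobutyl]methyl}-5-hydroxy-2,3-dimethyl-8-(3-methylbut-2-en-1-yl)-4,7-dioxo-3,4,7,8-tetrahydro-2H-chromen-6-yl]octanoate | C=C(C)[C@@H]1C[C@H](C[C@]2(CC=C(C)C)C(=O)C([C@@H](CCCCC)CC(=O)OC)=C(O)C3=C2O[C@H](C)[C@@H](C)C3=O)C1(C)C
F2 | step 15 | methyl (2R,3R)-4-[(tert-butyldimethylsilyl)oxy]-6-{2-[(1R,3S)-2,2-dimethyl-3-(prop-1-en-2-yl)cyclobutyl]ethylidene}-2,3-dimethyl-3,6-dihydro-2H-pyran-5-carboxylate (alkene geometry unassigned) | COC(=O)C1=C(O[Si](C)(C)C(C)(C)C)[C@H](C)[C@@H](C)OC1=CC[C@H]1C[C@@H](C(C)=C)C1(C)C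
F3 | step 5 | (1S,3S)-2,2-dimethyl-3-(prop-1-en-2-yl)cyclobutane-1-carbaldehyde | O=C[C@H]1C[C@@H](C(C)=C)C1(C)C
F4 | step 5 | methyl (4E)-5-[(1R,3S)-2,2-dimethyl-3-(prop-1-en-2-yl)cyclobutyl]-3-oxopent-4-enoate | COC(=O)CC(=O)/C=C/[C@H]1C[C@@H](C(C)=C)C1(C)C
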